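**Retrosynthetic overview**

1. Target ⇐ Schenck ene reaction of singlet oxygen on the 7(11)-en-8-one (O to C11, alkene moves to C6=C7) ⇐ esterification of the 3α-alcohol with (2S,3R)-2,3-dimethyloxirane-2-carboxylic acid, made from tiglic acid by reduction, Sharpless epoxidation and oxidation.
2. 3α-Alcohol ⇐ bicyclic 3α-silyloxy-4β-hydroxy-8-ketone by acetylation at O4, acetone aldol–dehydration at C7 and desilylation.
3. Bicyclic ketone ⇐ acyclic (3R,6E)-3,10-bis(silyloxy)-6-methylundeca-6,10-dien-2-one in one cationic cascade: C4–C5 closes ring A first, C9–C10 closes ring B second. The strategy rests on three atoms: ring A carbon C4, which carries a methyl group and oxygen next to the C3 oxygen (an attacked methyl ketone); the quaternary C10 shared by rings A and B (a tertiary cation); and the C8 ketone of ring B (the end of an enol ether).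
4. Acyclic ketone ⇐ Weinreb amide (ketone unmasked last, so that enol silylation meets only one methyl ketone) ⇐ Negishi sp3–sp2 coupling of an alkylzinc from (R)-α-hydroxy-γ-butyrolactone with an (E)-2-iodoalkene from 2-(2-bromoethyl)-2-methyl-1,3-dioxolane and 1-propynyllithium.

Key step: step 10

Remark on the chemistry: bicyclic compounds carry eudesmane numbering (methyl C15 on C4, methyl C14 on C10). The cyclisation product has no C11–C13 and is named as an 11,12,13-trinoreudesmane. Chain atoms C2, C3, C6, C7, C10 and C11 of the acyclic ketone become ring atoms C4, C3, C10, C5, C8 and C9. The lactone, the bromo ketal and 1-propynyllithium are assumed to be purchased.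

**Route**

Step 1
Reactants: 1 (R)-α-hydroxy-γ-butyrolactone [(3R)-3-hydroxydihydrofuran-2(3H)-one]
Product: 2 (3R)-3-(tert-butyldimethylsilyloxy)dihydrofuran-2(3H)-one
Conditions: TBSCl, imidazole, DMF, rt
Reagents that add atoms: tert-butyldimethylsilyl chloride, CC(C)(C)[Si](C)(C)Cl
Why: Imidazole-promoted silylation of a secondary alcohol, which leaves the stereocenter (the later C3) untouched.

Step 2
Reactants: 2 (3R)-3-(tert-butyldimethylsilyloxy)dihydrofuran-2(3H)-one
Product: 3 (2R)-2-(tert-butyldimethylsilyloxy)-4-hydroxy-N-methoxy-N-methylbutanamide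
Conditions: MeNHOMe·HCl, Me3Al, CH2Cl2, 0 °C to rt; aqueous potassium sodium tartrate work-up
Reagents that add atoms: N,O-dimethylhydroxylamine hydrochloride, CNOC.Cl
Why: Weinreb aminolysis of the lactone by the aluminium amide formed in the flask opens the ring without touching the α-stereocenter; the hydroxy amide should be used at once because it can relactonise.

Step 3
Reactants: 3 (2R)-2-(tert-butyldimethylsilyloxy)-4-hydroxy-N-methoxy-N-methylbutanamide
Product: 4 (2R)-2-(tert-butyldimethylsilyloxy)-4-iodo-N-methoxy-N-methylbutanamide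
Conditions: I2, PPh3, imidazole, CH2Cl2, 0 °C
Reagents that add atoms: iodine, II
Why: Appel-type iodination of the primary alcohol (SN2 on the alkoxyphosphonium ion) under neutral conditions that spare the silyl ether and the amide.

Step 4
Reactants: 5 2-(2-bromoethyl)-2-methyl-1,3-dioxolane; 6 1-propynyllithium
Product: 7 2-methyl-2-(pent-3-yn-1-yl)-1,3-dioxolane
Conditions: THF/DMPU, 0 °C to rt
Reagents that add atoms: none
Why: SN2 alkylation of a lithium acetylide by a primary bromide in a dipolar medium.

Step 5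
Reactants: 7 2-methyl-2-(pent-3-yn-1-yl)-1,3-dioxolane
Product: 9 2-[(3E)-4-iodopent-3-en-1-yl]-2-methyl-1,3-dioxolane, via alkenylzirconocene chloride 8 (not isolated)
Conditions: Cp2Zr(H)Cl (excess), THF, 50 °C; then I2, 0 °C
Reagents that add atoms: iodine, II
Why: syn-Hydrozirconation with excess Schwartz reagent equilibrates zirconium to the less hindered, methyl-bearing alkyne carbon, and iodinolysis with retention fixes the E geometry (methyl cis to the chain) that becomes the C5=C10 alkene.

Step 6
Reactants: 4 (2R)-2-(tert-butyldimethylsilyloxy)-4-iodo-N-methoxy-N-methylbutanamide; 9 2-[(3E)-4-iodopent-3-en-1-yl]-2-methyl-1,3-dioxolane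
Product: 11 (2R,5E)-2-(tert-butyldimethylsilyloxy)-N-methoxy-N,5-dimethyl-8-(2-methyl-1,3-dioxolan-2-yl)oct-5-enamide, via alkylzinc iodide 10 (not isolated)
Conditions: Zn dust (activated), DMF, rt; then 9, Pd(OAc)2 (cat.), SPhos (cat.), rt to 40 °C
Reagents that add atoms: none
Why: Negishi sp3–sp2 coupling, in which zinc insertion tolerates the Weinreb amide and silyl ether and the alkenyl iodide couples with retention of the E geometry.

Step 7
Reactants: 11 (2R,5E)-2-(tert-butyldimethylsilyloxy)-N-methoxy-N,5-dimethyl-8-(2-methyl-1,3-dioxolan-2-yl)oct-5-enamide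
Product: 12 (2R,5E)-2-(tert-butyldimethylsilyloxy)-N-methoxy-N,5-dimethyl-9-oxodec-5-enamide
Conditions: PPTS (cat.), acetone/H2O, 50 °C
Reagents that add atoms: water, O
Why: Mild acid hydrolysis of the dioxolane, to which the secondary TBS ether, the Weinreb amide and the trisubstituted alkene are stable.

Step 8
Reactants: 12 (2R,5E)-2-(tert-butyldimethylsilyloxy)-N-methoxy-N,5-dimethyl-9-oxodec-5-enamide
Product: 14 (2R,5E)-2,9-bis(tert-butyldimethylsilyloxy)-N-methoxy-N,5-dimethyldeca-5,9-dienamide, via potassium enolate 13 (not isolated)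
Conditions: KN(SiMe3)2, THF, −78 °C; then TBSCl, −78 to 0 °C
Reagents that add atoms: tert-butyldimethylsilyl chloride, CC(C)(C)[Si](C)(C)Cl
Why: Kinetic deprotonation of the methyl ketone at its methyl group and O-silylation give the terminal enol silane; the only other carbonyl is the far less acidic Weinreb amide, which is why the initiating ketone is still masked here, and any minor internal enol silane is removed after the cascade.

Step 9
Reactants: 14 (2R,5E)-2,9-bis(tert-butyldimethylsilyloxy)-N-methoxy-N,5-dimethyldeca-5,9-dienamide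
Product: 15 (3R,6E)-3,10-bis(tert-butyldimethylsilyloxy)-6-methylundeca-6,10-dien-2-one
Conditions: MeMgBr, THF, −78 to 0 °C; aqueous NaH2PO4/Na2HPO4 (pH 7) work-up
Reagents that add atoms: methylmagnesium bromide, C[Mg]Br
Why: Weinreb ketone synthesis, in which the chelated tetrahedral adduct stops at the ketone, the α-silyloxy stereocenter is not enolised and the TBS enol ether is inert to the Grignard reagent and to a buffered work-up.

Step 10
Reactants: 15 (3R,6E)-3,10-bis(tert-butyldimethylsilyloxy)-6-methylundeca-6,10-dien-2-one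
Product: 16 (3R,4R,5R,10R)-3-(tert-butyldimethylsilyloxy)-4-hydroxy-11,12,13-trinoreudesman-8-one [(4aR,5R,6R,8aR)-6-(tert-butyldimethylsilyloxy)-5-hydroxy-5,8a-dimethyloctahydronaphthalen-2(1H)-one; trans-decalin, 3α-OTBS and 4β-OH axial, 4α-CH3, 5α-H, 10β-CH3]
Conditions: BF3·OEt2, 2,6-di-tert-butyl-4-methylpyridine, CH2Cl2 (high dilution), −78 to −40 °C; then aqueous NaHCO3
Reagents that add atoms: none
Why: BF3 binds the C2 ketone of 15 (ring carbon C4), the electron-rich CH carbon of the E alkene (C5) attacks it, and the tertiary C10 cation is captured by the CH2 terminus (C9) of the silyl enol ether, whose silyl group leaves as the fluoride and uncovers the C8 ketone; the closest known reactions are Lewis acid promoted carbonyl-initiated (Prins-type) cation–olefin cyclisations and polyene cyclisations terminated by enol silanes. Ring A closes 6-endo with respect to the C5=C10 alkene (C4–C5 bond) and ring B closes 6-endo with respect to the enol ether (C9–C10 bond), both through chairs. C5 and C10 follow from antiperiplanar addition across the E alkene in the chair–chair array, which places H5 anti to the C10 methyl (trans-decalin). At C4 the methyl group should take the equatorial site, away from the C10 methyl, so that the complexed oxygen ends axial (4β). The absolute sense comes from C3: in the reactive chair the silyloxy group is axial and antiperiplanar to the complexed carbonyl (opposed dipoles), which fixes the ketone face that the alkene attacks. The step needs this non-chelated chair to win over the one with an equatorial silyloxy group, which is why a monodentate acid and a bulky, non-chelating TBS ether are used, and it needs ring B to close faster than proton loss or desilylation, which the nucleophilic enol silane, the hindered pyridine and high dilution should secure.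

Step 11
Reactants: 16 3α-(tert-butyldimethylsilyloxy)-4β-hydroxy-11,12,13-trinor-5α-eudesman-8-one
Product: 17 4β-acetoxy-3α-(tert-butyldimethylsilyloxy)-11,12,13-trinor-5α-eudesman-8-one
Conditions: Ac2O, DMAP, Et3N, CH2Cl2, 40 °C
Reagents that add atoms: acetic anhydride, CC(=O)OC(C)=O
Why: DMAP-catalysed (Steglich-type) acylation of the tertiary alcohol, run under forcing conditions because the hydroxyl is axial and syn to the C10 methyl, with the ketone and silyl ether inert.

Step 12
Reactants: 17 4β-acetoxy-3α-(tert-butyldimethylsilyloxy)-11,12,13-trinor-5α-eudesman-8-one; 18 acetone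
Product: 20 4β-acetoxy-3α-(tert-butyldimethylsilyloxy)-11-hydroxy-5α-eudesman-8-one (C7 epimers), via lithium C7 enolate 19 (not isolated)
Conditions: LiN(iPr)2, THF, −78 °C; then acetone, −78 °C; AcOH quench at −78 °C
Reagents that add atoms: none
Why: Kinetic deprotonation should occur at C7 because C9 is flanked by the quaternary C10, and the lithium enolate adds to acetone (aldol addition); the new C7 center is not controlled and is removed in the next step.

Step 13
Reactants: 20 4β-acetoxy-3α-(tert-butyldimethylsilyloxy)-11-hydroxy-5α-eudesman-8-one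
Product: 22 4β-acetoxy-3α-(tert-butyldimethylsilyloxy)-5α-eudesm-7(11)-en-8-one, via tertiary mesylate 21 (not isolated)
Conditions: MsCl, Et3N, CH2Cl2, 0 °C; then DBU, rt
Reagents that add atoms: none
Why: Mesylation of the tertiary aldol hydroxyl and base-induced E1cB elimination through the C7 enolate give the conjugated isopropylidene ketone, and DBU brings any isopropenyl isomer into conjugation.

Step 14
Reactants: 22 4β-acetoxy-3α-(tert-butyldimethylsilyloxy)-5α-eudesm-7(11)-en-8-one
Product: 23 4β-acetoxy-3α-hydroxy-5α-eudesm-7(11)-en-8-one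
Conditions: HF (aq.), MeCN, 0 °C to rt
Reagents that add atoms: none
Why: Fluoride cleavage of the secondary TBS ether under mildly acidic conditions, where the trans-diaxial arrangement of O3 and the C4 acetate rules out acetyl migration.

Step 15
Reactants: 24 tiglic acid
Product: 25 (2E)-2-methylbut-2-en-1-ol
Conditions: LiAlH4, Et2O, 0 °C to rt
Reagents that add atoms: none
Why: Hydride reduction of the carboxylic acid to the allylic alcohol, which leaves the trisubstituted alkene and its E geometry intact.

Step 16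
Reactants: 25 (2E)-2-methylbut-2-en-1-ol
Product: 26 [(2R,3R)-2,3-dimethyloxiran-2-yl]methanol
Conditions: Ti(OiPr)4 (cat.), D-(−)-diethyl tartrate (cat.), t-BuOOH, 4 Å MS, CH2Cl2, −20 °C
Reagents that add atoms: tert-butyl hydroperoxide, CC(C)(C)OO
Why: Sharpless asymmetric epoxidation, in which the D-(−)-tartrate directs oxygen to the alkene face that gives the (2R,3R)-epoxy alcohol and the E alkene fixes the two methyl groups cis on the oxirane.

Step 17
Reactants: 26 [(2R,3R)-2,3-dimethyloxiran-2-yl]methanol
Product: 27 (2S,3R)-2,3-dimethyloxirane-2-carboxylic acid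
Conditions: RuCl3 (cat.), NaIO4, MeCN/EtOAc/H2O, 0 °C to rt
Reagents that add atoms: water, O
Why: Oxidation of the primary alcohol to the acid by RuO4 generated in the flask, which does not open the epoxide; the C2 descriptor changes from R to S only because the CIP priorities change.

Step 18
Reactants: 23 4β-acetoxy-3α-hydroxy-5α-eudesm-7(11)-en-8-one; 27 (2S,3R)-2,3-dimethyloxirane-2-carboxylic acid
Product: 29 4β-acetoxy-8-oxo-5α-eudesm-7(11)-en-3α-yl (2S,3R)-2,3-dimethyloxirane-2-carboxylate, via mixed anhydride 28 (not isolated)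
Conditions: 2,4,6-trichlorobenzoyl chloride, Et3N, toluene, rt; then 23, DMAP, rt to 50 °C
Reagents that add atoms: none
Why: Yamaguchi esterification through the mixed anhydride and DMAP acyl transfer suits the hindered axial secondary alcohol, and the acid has no α-hydrogen, so its stereocenters cannot epimerise.

Step 19
Reactants: 29 4β-acetoxy-8-oxo-5α-eudesm-7(11)-en-3α-yl (2S,3R)-2,3-dimethyloxirane-2-carboxylate
Product: 30 4β-acetoxy-11-hydroperoxy-8-oxo-5α-eudesm-6-en-3α-yl (2S,3R)-2,3-dimethyloxirane-2-carboxylate (CNP0270248.1)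
Conditions: O2, visible light, tetraphenylporphyrin (cat.), CH2Cl2, −20 °C
Reagents that add atoms: oxygen, O=O
Why: Schenck ene reaction of singlet oxygen with the s-cis enone, in which oxygen bonds to the β-carbon C11 and the hydrogen is taken from C6, the alkyl group geminal to the carbonyl (gem selectivity of α,β-unsaturated carbonyl compounds), so the alkene moves to C6=C7 and no new stereocenter is formed.

**Compound list**

1 | (R)-α-hydroxy-γ-butyrolactone [(3R)-3-hydroxydihydrofuran-2(3H)-one] | O=C1OCC[C@H]1O | starting material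
2 | (3R)-3-(tert-butyldimethylsilyloxy)dihydrofuran-2(3H)-one | O=C1OCC[C@H]1O[Si](C)(C)C(C)(C)C | intermediate
3 | (2R)-2-(tert-butyldimethylsilyloxy)-4-hydroxy-N-methoxy-N-methylbutanamide | CON(C)C(=O)[C@H](O[Si](C)(C)C(C)(C)C)CCO | intermediate
4 | (2R)-2-(tert-butyldimethylsilyloxy)-4-iodo-N-methoxy-N-methylbutanamide | CON(C)C(=O)[C@H](O[Si](C)(C)C(C)(C)C)CCI | intermediate
5 | 2-(2-bromoethyl)-2-methyl-1,3-dioxolane | CC1(CCBr)OCCO1 | starting material
6 | 1-propynyllithium | CC#C[Li] | starting material
7 | 2-methyl-2-(pent-3-yn-1-yl)-1,3-dioxolane | CC#CCCC1(C)OCCO1 | intermediate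
8 | chloro[(2E)-5-(2-methyl-1,3-dioxolan-2-yl)pent-2-en-2-yl]zirconocene (not isolated) | Cl[Zr](C1C=CC=C1)(C1C=CC=C1)/C(C)=C/CCC1(C)OCCO1 | intermediate
9 | 2-[(3E)-4-iodopent-3-en-1-yl]-2-methyl-1,3-dioxolane | I/C(C)=C/CCC1(C)OCCO1 | intermediate
10 | [(3R)-3-(tert-butyldimethylsilyloxy)-4-[methoxy(methyl)amino]-4-oxobutyl]zinc iodide (not isolated) | CON(C)C(=O)[C@H](O[Si](C)(C)C(C)(C)C)CC[Zn]I | intermediate
11 | (2R,5E)-2-(tert-butyldimethylsilyloxy)-N-methoxy-N,5-dimethyl-8-(2-methyl-1,3-dioxolan-2-yl)oct-5-enamide | CON(C)C(=O)[C@H](O[Si](C)(C)C(C)(C)C)CC/C(C)=C/CCC1(C)OCCO1 | intermediate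
12 | (2R,5E)-2-(tert-butyldimethylsilyloxy)-N-methoxy-N,5-dimethyl-9-oxodec-5-enamide | CON(C)C(=O)[C@H](O[Si](C)(C)C(C)(C)C)CC/C(C)=C/CCC(C)=O | intermediate
13 | potassium enolate of 12 at the terminal methyl (not isolated) | CON(C)C(=O)[C@H](O[Si](C)(C)C(C)(C)C)CC/C(C)=C/CCC(=C)O[K] | intermediate
14 | (2R,5E)-2,9-bis(tert-butyldimethylsilyloxy)-N-methoxy-N,5-dimethyldeca-5,9-dienamide | CON(C)C(=O)[C@H](O[Si](C)(C)C(C)(C)C)CC/C(C)=C/CCC(=C)O[Si](C)(C)C(C)(C)C | intermediate
15 | (3R,6E)-3,10-bis(tert-butyldimethylsilyloxy)-6-methylundeca-6,10-dien-2-one | CC(=O)[C@H](O[Si](C)(C)C(C)(C)C)CC/C(C)=C/CCC(=C)O[Si](C)(C)C(C)(C)C | intermediate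
16 | (3R,4R,5R,10R)-3-(tert-butyldimethylsilyloxy)-4-hydroxy-11,12,13-trinoreudesman-8-one (3α-OTBS, 4β-OH, 5α-H, 10β-CH3) | O[C@]1(C)[C@@H]2CCC(=O)C[C@@]2(C)CC[C@H]1O[Si](C)(C)C(C)(C)C | intermediate
17 | 4β-acetoxy-3α-(tert-butyldimethylsilyloxy)-11,12,13-trinor-5α-eudesman-8-one | CC(=O)O[C@]1(C)[C@@H]2CCC(=O)C[C@@]2(C)CC[C@H]1O[Si](C)(C)C(C)(C)C | intermediate
18 | acetone | CC(C)=O | starting material
19 | lithium C7(8)-enolate of 17 (not isolated) | CC(=O)O[C@]1(C)[C@@H]2CC=C(O[Li])C[C@@]2(C)CC[C@H]1O[Si](C)(C)C(C)(C)C | intermediate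
20 | 4β-acetoxy-3α-(tert-butyldimethylsilyloxy)-11-hydroxy-5α-eudesman-8-one (C7 not controlled) | CC(=O)O[C@]1(C)[C@@H]2CC(C(C)(C)O)C(=O)C[C@@]2(C)CC[C@H]1O[Si](C)(C)C(C)(C)C | intermediate
21 | C11 methanesulfonate of 20 (not isolated) | CC(=O)O[C@]1(C)[C@@H]2CC(C(C)(C)OS(C)(=O)=O)C(=O)C[C@@]2(C)CC[C@H]1O[Si](C)(C)C(C)(C)C | intermediate
22 | 4β-acetoxy-3α-(tert-butyldimethylsilyloxy)-5α-eudesm-7(11)-en-8-one | CC(=O)O[C@]1(C)[C@@H]2CC(=C(C)C)C(=O)C[C@@]2(C)CC[C@H]1O[Si](C)(C)C(C)(C)C | intermediate
23 | 4β-acetoxy-3α-hydroxy-5α-eudesm-7(11)-en-8-one | CC(=O)O[C@]1(C)[C@@H]2CC(=C(C)C)C(=O)C[C@@]2(C)CC[C@H]1O | intermediate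
24 | tiglic acid | C/C=C(\C)C(=O)O | starting material
25 | (2E)-2-methylbut-2-en-1-ol | C/C=C(\C)CO | intermediate
26 | [(2R,3R)-2,3-dimethyloxiran-2-yl]methanol | OC[C@@]1(C)O[C@@H]1C | intermediate
27 | (2S,3R)-2,3-dimethyloxirane-2-carboxylic acid | OC(=O)[C@@]1(C)O[C@@H]1C | intermediate
28 | (2S,3R)-2,3-dimethyloxirane-2-carboxylic 2,4,6-trichlorobenzoic anhydride (not isolated) | O=C(OC(=O)[C@@]1(C)O[C@@H]1C)c1c(Cl)cc(Cl)cc1Cl | intermediate
29 | 4β-acetoxy-8-oxo-5α-eudesm-7(11)-en-3α-yl (2S,3R)-2,3-dimethyloxirane-2-carboxylate | CC(=O)O[C@]1(C)[C@@H]2CC(=C(C)C)C(=O)C[C@@]2(C)CC[C@H]1OC(=O)[C@@]1(C)O[C@@H]1C | intermediate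
30 | (3R,4R,5R,10R)-4-acetoxy-11-hydroperoxy-8-oxoeudesm-6-en-3-yl (2S,3R)-2,3-dimethyloxirane-2-carboxylate (CNP0270248.1) | CC(=O)O[C@]1(C)[C@@H]2C=C(C(C)(C)OO)C(=O)C[C@@]2(C)CC[C@H]1OC(=O)[C@@]1(C)O[C@@H]1C | target

**Step count**

Total steps: 19. Longest linear sequence: 14 steps (1, 2, 3, 6–14, 18, 19). The cyclisation precursor 15 is reached in 9 steps (7 in the longest line).

**Steps most likely to fail**

1. Step 10. The alkene may attack through the other chair, the one with an equatorial silyloxy group, which is the opposite ketone face and leads to the diastereomeric series. The ketone may also be activated so slowly that desilylation of the terminator or proton loss from the C10 cation takes over. The fallback moves the initiating carbon to the aldehyde level and builds the C4 carbinol afterwards on the rigid decalin. An aldehyde is far more electrophilic, has no methyl group that eclipses the axial silyloxy group in the chair, and is the case where dipole control by an α-silyloxy group under BF3 is best founded. The fallback sets out from 14 and comes back at 16. iBu2AlH (THF, −78 °C) should reduce the Weinreb amide to (2R,5E)-2,9-bis(tert-butyldimethylsilyloxy)-5-methyldeca-5,9-dienal F1. BF3·OEt2 with the hindered pyridine in dilute CH2Cl2 at −78 °C should close both rings to 3α-(tert-butyldimethylsilyloxy)-4-hydroxy-11,12,13,15-tetranor-5α-eudesman-8-one F2, whose C4 configuration does not matter. Ethylene glycol and PPTS in refluxing benzene would mask the C8 ketone as the 8,8-ethylenedioxy ketal F3. Dess–Martin periodinane would oxidise the carbinol to 3α-(tert-butyldimethylsilyloxy)-8,8-ethylenedioxy-11,12,13,15-tetranor-5α-eudesman-4-one F4. MeMgBr (THF, −78 °C) should attack along the equatorial path, because the axial path is closed by the syn-axial C10 methyl, and give 3α-(tert-butyldimethylsilyloxy)-8,8-ethylenedioxy-11,12,13-trinor-5α-eudesman-4β-ol F5. PPTS in acetone/water then removes the ketal to give 16.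

2. Step 19. Abstraction of a methyl hydrogen (C12 or C13, oxygen then bonding to C7) may compete with abstraction of H6, and peroxide may be lost when regioisomers have to be separated from the fully acylated, base-sensitive final product. The fallback moves the oxygenation one stage back and carries the peroxide in protected form, so that the separation is done on a simpler intermediate. It sets out from 23 and comes back at 30. Photooxygenation of 23 (O2, visible light, tetraphenylporphyrin, CH2Cl2, −20 °C) should give 4β-acetoxy-11-hydroperoxy-3α-hydroxy-5α-eudesm-6-en-8-one F6, which is purified at this stage. TESCl and imidazole at −20 °C should silylate the more acidic hydroperoxide in preference to the hindered axial alcohol and give 4β-acetoxy-3α-hydroxy-11-(triethylsilylperoxy)-5α-eudesm-6-en-8-one F7. Acylation with mixed anhydride 28 and DMAP, as in step 18, would give 4β-acetoxy-8-oxo-11-(triethylsilylperoxy)-5α-eudesm-6-en-3α-yl (2S,3R)-2,3-dimethyloxirane-2-carboxylate F8. HF·pyridine in THF at 0 °C then frees the hydroperoxide to give 30.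

3. Step 11. Acyl transfer to the axial tertiary hydroxyl, which is syn to the C10 methyl, may stay incomplete, and forcing conditions may form the enol acetate of the ketone. The fallback acylates the lithium alkoxide instead and folds this into the aldol step. It sets out from 16 and comes back at 22. LiN(iPr)2 (2.2 equiv, THF, −78 °C) should give the dilithium C4 alkoxide C7 enolate F9. Acetone at −78 °C would convert it into the dilithium 4,11-dialkoxide of the aldol adduct F10. Quenching with excess Ac2O (−78 to 0 °C) should acetylate both alkoxides to 4β,11-diacetoxy-3α-(tert-butyldimethylsilyloxy)-5α-eudesman-8-one F11. DBU in CH2Cl2 at rt then eliminates acetic acid by the E1cB path to give 22.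

**Further compounds**

F1 | step 10 | (2R,5E)-2,9-bis(tert-butyldimethylsilyloxy)-5-methyldeca-5,9-dienal | O=C[C@H](O[Si](C)(C)C(C)(C)C)CC/C(C)=C/CCC(=C)O[Si](C)(C)C(C)(C)C
F2 | step 10 | 3α-(tert-butyldimethylsilyloxy)-4-hydroxy-11,12,13,15-tetranor-5α-eudesman-8-one (C4 epimers) | OC1[C@@H]2CCC(=O)C[C@@]2(C)CC[C@H]1O[Si](C)(C)C(C)(C)C
F3 | step 10 | 3α-(tert-butyldimethylsilyloxy)-8,8-ethylenedioxy-11,12,13,15-tetranor-5α-eudesman-4-ol (C4 epimers) | OC1[C@@H]2CCC3(OCCO3)C[C@@]2(C)CC[C@H]1O[Si](C)(C)C(C)(C)C
F4 | step 10 | 3α-(tert-butyldimethylsilyloxy)-8,8-ethylenedioxy-11,12,13,15-tetranor-5α-eudesman-4-one | O=C1[C@@H]2CCC3(OCCO3)C[C@@]2(C)CC[C@H]1O[Si](C)(C)C(C)(C)C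
F5 | step 10 | 3α-(tert-butyldimethylsilyloxy)-8,8-ethylenedioxy-11,12,13-trinor-5α-eudesman-4β-ol | O[C@]1(C)[C@@H]2CCC3(OCCO3)C[C@@]2(C)CC[C@H]1O[Si](C)(C)C(C)(C)C
F6 | step 19 | 4β-acetoxy-11-hydroperoxy-3α-hydroxy-5α-eudesm-6-en-8-one | CC(=O)O[C@]1(C)[C@@H]2C=C(C(C)(C)OO)C(=O)C[C@@]2(C)CC[C@H]1O
F7 | step 19 | 4β-acetoxy-3α-hydroxy-11-(triethylsilylperoxy)-5α-eudesm-6-en-8-one | CC(=O)O[C@]1(C)[C@@H]2C=C(C(C)(C)OO[Si](CC)(CC)CC)C(=O)C[C@@]2(C)CC[C@H]1O
F8 | step 19 | 4β-acetoxy-8-oxo-11-(triethylsilylperoxy)-5α-eudesm-6-en-3α-yl (2S,3R)-2,3-dimethyloxirane-2-carboxylate | CC(=O)O[C@]1(C)[C@@H]2C=C(C(C)(C)OO[Si](CC)(CC)CC)C(=O)C[C@@]2(C)CC[C@H]1OC(=O)[C@@]1(C)O[C@@H]1C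
F9 | step 11 | dilithium C4 alkoxide C7(8)-enolate of 16 | [Li]O[C@]1(C)[C@@H]2CC=C(O[Li])C[C@@]2(C)CC[C@H]1O[Si](C)(C)C(C)(C)C
F10 | step 11 | dilithium 4,11-dialkoxide of 3α-(tert-butyldimethylsilyloxy)-4β,11-dihydroxy-5α-eudesman-8-one (C7 not controlled) | [Li]O[C@]1(C)[C@@H]2CC(C(C)(C)O[Li])C(=O)C[C@@]2(C)CC[C@H]1O[Si](C)(C)C(C)(C)C
F11 | step 11 | 4β,11-diacetoxy-3α-(tert-butyldimethylsilyloxy)-5α-eudesman-8-one (C7 not controlled) | CC(=O)O[C@]1(C)[C@@H]2CC(C(C)(C)OC(C)=O)C(=O)C[C@@]2(C)CC[C@H]1O[Si](C)(C)C(C)(C)C
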